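## Retrosynthetic overview

- The target is reached by hydrogenolysis of two aryl benzyl ethers from the dibenzyl β-acetoxy ketone; the acetate and ketone survive neutral H2, Pd/C.
- The β-acetoxy ketone comes from oxidation of the free carbinol of the mono-acetate of a C2-symmetric anti-1,3-diol. The two hydroxyls of the (3S,5S)-diol are homotopic, so mono-acetylation gives one compound and the surviving acetoxy centre is S.
- The (3S,5S)-diol comes from Noyori hydrogenation of the 1,3-diketone tetrahydrocurcumin with an (S)-BINAP ruthenium catalyst (sets both stereocentres), followed by benzylation of the phenols.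
- No ring is formed and no C–C bond is made: both aryl rings and the whole seven-carbon chain come intact from tetrahydrocurcumin.

Assumption: tetrahydrocurcumin is taken as a commercial starting material.

## Route

Step 1
Reactants: 1 tetrahydrocurcumin [1,7-bis(4-hydroxy-3-methoxyphenyl)heptane-3,5-dione]
Product: 3 (3S,5S)-1,7-bis(4-hydroxy-3-methoxyphenyl)heptane-3,5-diol, via (S)-hexahydrocurcumin 2 (not isolated)
Conditions: H2 (60 bar), [RuCl(p-cymene)((S)-BINAP)]Cl (1 mol %), MeOH, 50 °C
Reagents that add atoms: none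
Why: Noyori asymmetric hydrogenation of a 1,3-diketone: the (S)-BINAP ruthenium catalyst chelates the β-dicarbonyl unit and reduces each C=O from the same enantioface, so the first reduction sets 5S in 2 and the matched, hydroxyl-assisted second reduction sets the other centre anti to give (3S,5S)-3 (the same sense as pentane-2,4-dione giving the (S,S)-diol with (S)-BINAP), while phenols and arenes are untouched.

Step 2
Reactants: 3 (3S,5S)-1,7-bis(4-hydroxy-3-methoxyphenyl)heptane-3,5-diol
Product: 4 (3S,5S)-1,7-bis[4-(benzyloxy)-3-methoxyphenyl]heptane-3,5-diol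
Conditions: BnBr (2.2 equiv), K2CO3 (3 equiv), acetone, reflux
Reagents that add atoms: benzyl bromide, BrCc1ccccc1
Why: Williamson ether synthesis in which K2CO3 deprotonates only the phenols and not the secondary alcohols, so the two phenolic oxygens are benzylated selectively; it is placed after the hydrogenation because the free 1,3-diketone of 1 would C-benzylate.

Step 3
Reactants: 4 (3S,5S)-1,7-bis[4-(benzyloxy)-3-methoxyphenyl]heptane-3,5-diol
Product: 6 (3S,5S)-1,7-bis[4-(benzyloxy)-3-methoxyphenyl]-5-hydroxyheptan-3-yl acetate, via cyclic methyl orthoacetate 5 (not isolated)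
Conditions: MeC(OMe)3 (1.5 equiv), PPTS (cat.), CH2Cl2, rt; then H2O, rt
Reagents that add atoms: trimethyl orthoacetate, CC(OC)(OC)OC; water, O
Why: Acid-catalysed orthoester exchange closes the 1,3-diol to a 2-methoxy-2-methyl-1,3-dioxane and water opens the derived dioxanylium ion to the mono-acetate (orthoester mono-acylation of a diol); because the two carbinols of the C2-symmetric diol are homotopic, either ring opening and any later 1,3-acetyl shift give the same single compound and no stereocentre is touched.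

Step 4
Reactants: 6 (3S,5S)-1,7-bis[4-(benzyloxy)-3-methoxyphenyl]-5-hydroxyheptan-3-yl acetate
Product: 7 (3S)-1,7-bis[4-(benzyloxy)-3-methoxyphenyl]-5-oxoheptan-3-yl acetate
Conditions: Dess–Martin periodinane (1.3 equiv), CH2Cl2, 0 °C to rt
Reagents that add atoms: none
Why: Dess–Martin oxidation turns the remaining secondary alcohol into the ketone under non-basic conditions that spare the β-acetoxy group, the benzyl ethers and the arenes, leaving the acetoxy-bearing carbon as the only stereocentre with S configuration.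

Step 5
Reactants: 7 (3S)-1,7-bis[4-(benzyloxy)-3-methoxyphenyl]-5-oxoheptan-3-yl acetate
Product: 8 (3S)-1,7-bis(4-hydroxy-3-methoxyphenyl)-5-oxoheptan-3-yl acetate
Conditions: H2 (1 atm), 10% Pd/C, EtOAc, rt
Reagents that add atoms: none
Why: Catalytic hydrogenolysis of the two aryl benzyl ethers over palladium on carbon in a neutral solvent frees both phenols, while the aliphatic ketone, the non-benzylic secondary acetate and the stereocentre are inert.

## Compound list

1 | tetrahydrocurcumin, 1,7-bis(4-hydroxy-3-methoxyphenyl)heptane-3,5-dione | COc1cc(CCC(=O)CC(=O)CCc2ccc(O)c(OC)c2)ccc1O | starting material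
2 | (S)-hexahydrocurcumin, (5S)-5-hydroxy-1,7-bis(4-hydroxy-3-methoxyphenyl)heptan-3-one | COc1cc(CCC(=O)C[C@H](CCc2ccc(O)c(OC)c2)O)ccc1O | intermediate
3 | (3S,5S)-1,7-bis(4-hydroxy-3-methoxyphenyl)heptane-3,5-diol | COc1cc(CC[C@H](O)C[C@H](CCc2ccc(O)c(OC)c2)O)ccc1O | intermediate
4 | (3S,5S)-1,7-bis[4-(benzyloxy)-3-methoxyphenyl]heptane-3,5-diol | COc1cc(CC[C@H](O)C[C@H](CCc2ccc(OCc3ccccc3)c(OC)c2)O)ccc1OCc1ccccc1 | intermediate
5 | cyclic methyl orthoacetate, (4S,6S)-4,6-bis{2-[4-(benzyloxy)-3-methoxyphenyl]ethyl}-2-methoxy-2-methyl-1,3-dioxane | COc1cc(CC[C@H](O2)C[C@H](CCc3ccc(OCc4ccccc4)c(OC)c3)OC2(C)OC)ccc1OCc1ccccc1 | intermediate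
6 | (3S,5S)-1,7-bis[4-(benzyloxy)-3-methoxyphenyl]-5-hydroxyheptan-3-yl acetate | COc1cc(CC[C@H](O)C[C@H](CCc2ccc(OCc3ccccc3)c(OC)c2)OC(C)=O)ccc1OCc1ccccc1 | intermediate
7 | (3S)-1,7-bis[4-(benzyloxy)-3-methoxyphenyl]-5-oxoheptan-3-yl acetate | COc1cc(CCC(=O)C[C@H](CCc2ccc(OCc3ccccc3)c(OC)c2)OC(C)=O)ccc1OCc1ccccc1 | intermediate
8 | (3S)-1,7-bis(4-hydroxy-3-methoxyphenyl)-5-oxoheptan-3-yl acetate, (5S)-5-acetoxyhexahydrocurcumin | COc1cc(CCC(=O)C[C@H](CCc2ccc(O)c(OC)c2)OC(C)=O)ccc1O | target

## Step count and risks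

Total step count: 5. Longest linear sequence: 5.

The three steps most likely to fail:

**Step 1 (asymmetric hydrogenation).** The free phenols and the strongly enolised diketone may slow the catalyst, and any meso-diol formed lowers the final ee unless it is removed at 4 by crystallisation or chromatography. The fallback sets out from 1 and comes back to the route at 4, bypassing 3. Compound 1 is treated with BF3·OEt2 in CH2Cl2 at rt to give the difluoroboron chelate of tetrahydrocurcumin F1, in which the diketone is masked and cannot C-alkylate. BnBr and K2CO3 in acetone then give the bis(benzyl ether) of the chelate F2. Boron is removed with Na2C2O4 in aqueous MeOH at 65 °C to give 1,7-bis[4-(benzyloxy)-3-methoxyphenyl]heptane-3,5-dione F3. Hydrogenation of this phenol-free diketone with [RuCl(p-cymene)((S)-BINAP)]Cl in MeOH/CH2Cl2 gives 4 directly.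

**Step 3 (mono-acetylation).** The cyclic orthoester of an anti-1,3-diol must carry one axial substituent and may form sluggishly or hydrolyse back to the diol. The fallback sets out from 4 and comes back at 6. Exhaustive acetylation with Ac2O, pyridine and catalytic DMAP gives the diacetate F4. One of its two homotopic acetates is then removed by partial methanolysis (K2CO3 0.3 equiv, MeOH, 0 °C, stopped near half conversion). This gives 6, and recovered F4 and 4 are recycled.

**Step 4 (oxidation next to a β-acetoxy group).** The product can lose acetic acid to the enone during reaction or on silica. The fallback sets out from 4 and comes back at 7, bypassing 6, so that the ketone is made before the acetate is installed. Mono-silylation with NaH (1 equiv) and TBSCl (1 equiv) in THF at 0 °C gives the mono-TBS ether F5. Dess–Martin oxidation gives the robust β-silyloxy ketone F6. HF·pyridine in THF at 0 °C frees the β-hydroxy ketone F7. Acetylation with Ac2O and pyridine at 0 °C then gives 7.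

## Further compounds

F1 | step 1 | difluoroboron chelate of tetrahydrocurcumin, 2,2-difluoro-4,6-bis[2-(4-hydroxy-3-methoxyphenyl)ethyl]-1,3,2-dioxaborinine | COc1cc(CCC2=CC(CCc3ccc(O)c(OC)c3)=[O+][B-](F)(F)O2)ccc1O
F2 | step 1 | bis(benzyl ether) of the chelate, 2,2-difluoro-4,6-bis{2-[4-(benzyloxy)-3-methoxyphenyl]ethyl}-1,3,2-dioxaborinine | COc1cc(CCC2=CC(CCc3ccc(OCc4ccccc4)c(OC)c3)=[O+][B-](F)(F)O2)ccc1OCc1ccccc1
F3 | step 1 | 1,7-bis[4-(benzyloxy)-3-methoxyphenyl]heptane-3,5-dione | COc1cc(CCC(=O)CC(=O)CCc2ccc(OCc3ccccc3)c(OC)c2)ccc1OCc1ccccc1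
F4 | step 3 | (3S,5S)-1,7-bis[4-(benzyloxy)-3-methoxyphenyl]heptane-3,5-diyl diacetate | COc1cc(CC[C@H](OC(C)=O)C[C@H](CCc2ccc(OCc3ccccc3)c(OC)c2)OC(C)=O)ccc1OCc1ccccc1
F5 | step 4 | (3S,5S)-1,7-bis[4-(benzyloxy)-3-methoxyphenyl]-5-[(tert-butyldimethylsilyl)oxy]heptan-3-ol | COc1cc(CC[C@H](O)C[C@H](CCc2ccc(OCc3ccccc3)c(OC)c2)O[Si](C)(C)C(C)(C)C)ccc1OCc1ccccc1
F6 | step 4 | (5S)-1,7-bis[4-(benzyloxy)-3-methoxyphenyl]-5-[(tert-butyldimethylsilyl)oxy]heptan-3-one | COc1cc(CCC(=O)C[C@H](CCc2ccc(OCc3ccccc3)c(OC)c2)O[Si](C)(C)C(C)(C)C)ccc1OCc1ccccc1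
F7 | step 4 | (5S)-1,7-bis[4-(benzyloxy)-3-methoxyphenyl]-5-hydroxyheptan-3-one | COc1cc(CCC(=O)C[C@H](CCc2ccc(OCc3ccccc3)c(OC)c2)O)ccc1OCc1ccccc1
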